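The side chain, numbered from the ring-bound CH2 as C1', is cut between C8' and C9', two adjacent methylenes that are both allylic (to C6'=C7' and to C10'=C11'). Both would normally be electrophiles, so C9' is made nucleophilic as a phenyl sulfone. In one operation the lithiated sulfone displaces the C8' bromide, joining the complete C16 chain, the masked quinone ring and the C12' stereocentre. The precursors are an aryl-geranyl C8' allylic bromide, carrying the quinone as its 2,5-dimethoxy-3-methylphenyl ether, and an (R)-configured 1,3-dioxane acetonide whose exocyclic E olefin ends in CH2SO2Ph.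

Key step: step 11

Remark: the target is read as 12'R with 2'E, 6'E and 10'E olefins; RAMP is taken to give the R centre by the usual topicity of SAMP/RAMP azaenolate alkylation, hydrazone C=N geometry is left undefined because hydrolysis erases it, and 23 is carried as both C9' epimers.

Step 1
Reactants: 1 4-methoxy-2-methylphenol
Product: 2 2-bromo-4-methoxy-6-methylphenol
Conditions: Br2 (1.0 equiv), CH2Cl2, 0 °C
Reagents that add atoms: bromine, BrBr
Why: Electrophilic aromatic bromination in which the free hydroxyl is the strongest director and, with its para position occupied by OMe, sends bromine to the one open ortho carbon.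

Step 2
Reactants: 2 2-bromo-4-methoxy-6-methylphenol
Product: 3 1-bromo-2,5-dimethoxy-3-methylbenzene
Conditions: MeI, K2CO3, acetone, reflux
Reagents that add atoms: iodomethane, CI
Why: Williamson O-methylation of the phenoxide, the only nucleophilic site present.

Step 3
Reactants: 3 1-bromo-2,5-dimethoxy-3-methylbenzene; 4 geranyl bromide
Product: 6 1-[(2E)-3,7-dimethylocta-2,6-dien-1-yl]-2,5-dimethoxy-3-methylbenzene, via arylmagnesium bromide 5 (not isolated)
Conditions: Mg, THF, reflux; then 4, CuI (5 mol %), THF, −20 to 0 °C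
Reagents that add atoms: none
Why: Grignard formation followed by copper-catalysed allylic substitution, in which the aryl copper species attacks the unhindered primary carbon of geranyl bromide (SN2, not SN2') and leaves the E olefin untouched.

Step 4
Reactants: 6 1-[(2E)-3,7-dimethylocta-2,6-dien-1-yl]-2,5-dimethoxy-3-methylbenzene
Product: 7 (2E,6E)-8-(2,5-dimethoxy-3-methylphenyl)-2,6-dimethylocta-2,6-dien-1-ol
Conditions: SeO2 (0.2 equiv), t-BuOOH, salicylic acid (cat.), CH2Cl2, 0 °C to rt
Reagents that add atoms: tert-butyl hydroperoxide, CC(C)(C)OO (terminal oxidant; its oxygen reaches C8' through catalytic SeO2, O=[Se]=O)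
Why: Sharpless catalytic SeO2 allylic oxidation (ene reaction then [2,3]-sigmatropic shift), which picks the E-methyl of the more accessible terminal C6'=C7' isopropylidene and gives the E allylic alcohol; any enal from over-oxidation can be returned to 7 with NaBH4.

Step 5
Reactants: 7 (2E,6E)-8-(2,5-dimethoxy-3-methylphenyl)-2,6-dimethylocta-2,6-dien-1-ol
Product: 8 (2E,6E)-8-bromo-1-(2,5-dimethoxy-3-methylphenyl)-3,7-dimethylocta-2,6-diene
Conditions: CBr4, PPh3, CH2Cl2, 0 °C
Reagents that add atoms: carbon tetrabromide, BrC(Br)(Br)Br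
Why: Appel reaction, a neutral SN2 displacement of the oxyphosphonium by bromide at a primary allylic carbon, so neither olefin shifts nor the electron-rich arene is attacked; 8 is used at once.

Step 6
Reactants: 9 2,2-dimethyl-1,3-dioxan-5-one; 10 RAMP, (R)-1-amino-2-(methoxymethyl)pyrrolidine
Product: 11 (R)-N-(2,2-dimethyl-1,3-dioxan-5-ylidene)-2-(methoxymethyl)pyrrolidin-1-amine
Conditions: cyclohexane, 4 Å molecular sieves, reflux
Reagents that add atoms: none
Why: Hydrazone condensation driven by removal of water; the symmetric ketone gives a single hydrazone.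

Step 7
Reactants: 11 (R)-N-(2,2-dimethyl-1,3-dioxan-5-ylidene)-2-(methoxymethyl)pyrrolidin-1-amine; 12 prenyl bromide
Product: 15 (4R)-2,2-dimethyl-4-(3-methylbut-2-en-1-yl)-1,3-dioxan-5-one, via lithium azaenolate 13 (not isolated), via prenylated RAMP hydrazone 14 (not isolated)
Conditions: t-BuLi, THF, −78 °C; 12, −100 °C to rt; then sat. aq. (CO2H)2, Et2O, rt
Reagents that add atoms: water, O
Why: Enders RAMP-hydrazone alkylation then mild hydrazone hydrolysis: the chelated lithium azaenolate is alkylated on the face left open by the methoxymethylpyrrolidine, which with RAMP sets C4 (the later C12') as R, and two-phase oxalic acid frees the ketone without touching the prenyl olefin, the acetonide or the new stereocentre.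

Step 8
Reactants: 15 (4R)-2,2-dimethyl-4-(3-methylbut-2-en-1-yl)-1,3-dioxan-5-one; 16 ethyl (triphenylphosphoranylidene)acetate
Product: 17 ethyl (2E)-2-[(4R)-2,2-dimethyl-4-(3-methylbut-2-en-1-yl)-1,3-dioxan-5-ylidene]acetate
Conditions: CH2Cl2, rt to 40 °C
Reagents that add atoms: none
Why: Wittig olefination with a stabilised, salt-free ylide too weakly basic to epimerise C4; allylic strain places the ester carbon beside the unsubstituted ring C6H2 and away from the C4 prenyl group, which is the 5E olefin, and a minor Z isomer would be removed by chromatography here.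

Step 9
Reactants: 17 ethyl (2E)-2-[(4R)-2,2-dimethyl-4-(3-methylbut-2-en-1-yl)-1,3-dioxan-5-ylidene]acetate
Product: 18 (2E)-2-[(4R)-2,2-dimethyl-4-(3-methylbut-2-en-1-yl)-1,3-dioxan-5-ylidene]ethan-1-ol
Conditions: i-Bu2AlH (2.2 equiv), CH2Cl2, −78 °C; aq. Rochelle salt
Reagents that add atoms: none
Why: DIBAL-H 1,2-reduction of a conjugated ester to the allylic alcohol, which at −78 °C leaves the acetonide, the olefin geometry and C4 unchanged.

Step 10
Reactants: 18 (2E)-2-[(4R)-2,2-dimethyl-4-(3-methylbut-2-en-1-yl)-1,3-dioxan-5-ylidene]ethan-1-ol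
Product: 21 (4R,5E)-2,2-dimethyl-4-(3-methylbut-2-en-1-yl)-5-[2-(phenylsulfonyl)ethylidene]-1,3-dioxane, via allylic mesylate 19 (not isolated), via allylic bromide 20 (not isolated)
Conditions: MsCl, Et3N, THF, −40 °C; LiBr, THF, −40 to 0 °C; then PhSO2Na, DMF, rt
Reagents that add atoms: sodium benzenesulfinate, [Na+].[O-]S(=O)c1ccccc1
Why: Mesylation, bromide exchange and sulfinate S-alkylation are three SN2 displacements at the primary allylic C9', acid-free so the acetonide survives, and the soft sulfur end of the sulfinate gives the sulfone without allylic shift.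

Step 11
Reactants: 21 (4R,5E)-2,2-dimethyl-4-(3-methylbut-2-en-1-yl)-5-[2-(phenylsulfonyl)ethylidene]-1,3-dioxane; 8 (2E,6E)-8-bromo-1-(2,5-dimethoxy-3-methylphenyl)-3,7-dimethylocta-2,6-diene
Product: 23 (4R,5E)-5-[(4E,8E)-10-(2,5-dimethoxy-3-methylphenyl)-4,8-dimethyl-2-(phenylsulfonyl)deca-4,8-dien-1-ylidene]-2,2-dimethyl-4-(3-methylbut-2-en-1-yl)-1,3-dioxane (both C9' epimers), via lithiated sulfone 22 (not isolated)
Conditions: n-BuLi (1.05 equiv), THF, −78 °C; then 8, THF, −78 to −40 °C; cold NH4Cl quench
Reagents that add atoms: none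
Why: n-BuLi removes the C9' proton of 21, which is both α to sulfur and allylic, and the resulting sulfonyl-stabilised allyl lithium 22 displaces bromide from the primary allylic C8' of 8 in an SN2 step that forms the C8'–C9' bond. The closest known reaction type is the alkylation of lithiated allylic sulfones by allylic halides used for polyprenyl chain coupling, which is also established for sulfones carrying a γ-alkoxymethyl group. No ring is closed. The only new stereocentre, C9', is uncontrolled and is deleted in step 12, while C12' is not acidic and keeps its R configuration. α- rather than γ-alkylation is secured because the charge is held next to sulfur and the γ-carbon C11' is fully substituted, and direct rather than transposed attack on 8 is secured because C8' is primary whereas C6' is a substituted olefinic carbon. The competing process, vinylogous β-elimination of an acetal oxygen from the anion, is held back by metalating at −78 °C, adding 8 at once and quenching cold; the acetonide and the aryl ethers do not react with one equivalent of base.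

Step 12
Reactants: 23 (4R,5E)-5-[(4E,8E)-10-(2,5-dimethoxy-3-methylphenyl)-4,8-dimethyl-2-(phenylsulfonyl)deca-4,8-dien-1-ylidene]-2,2-dimethyl-4-(3-methylbut-2-en-1-yl)-1,3-dioxane
Product: 24 (4R,5E)-5-[(4E,8E)-10-(2,5-dimethoxy-3-methylphenyl)-4,8-dimethyldeca-4,8-dien-1-ylidene]-2,2-dimethyl-4-(3-methylbut-2-en-1-yl)-1,3-dioxane
Conditions: PdCl2(dppp) (5 mol %), LiBHEt3 (2.5 equiv), THF, 0 °C to rt
Reagents that add atoms: none
Why: Palladium-catalysed reductive desulfonylation, in which zerovalent palladium formed in situ ionises the allylic C9'–S bond to an allylpalladium species and hydride from LiBHEt3 goes to the less substituted C9' terminus and not to the fully substituted C11', so C10'=C11' keeps its position and E geometry and both C9' epimers converge.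

Step 13
Reactants: 24 (4R,5E)-5-[(4E,8E)-10-(2,5-dimethoxy-3-methylphenyl)-4,8-dimethyldeca-4,8-dien-1-ylidene]-2,2-dimethyl-4-(3-methylbut-2-en-1-yl)-1,3-dioxane
Product: 25 (2E,6E,10E,12R)-1-(2,5-dimethoxy-3-methylphenyl)-11-(hydroxymethyl)-3,7,15-trimethylhexadeca-2,6,10,14-tetraen-12-ol
Conditions: AcOH/H2O/THF (3:1:1), 40 °C
Reagents that add atoms: none
Why: Acid-catalysed acetal hydrolysis of the six-membered acetonide under conditions too mild to ionise the allylic alcohols or to affect the trisubstituted olefins and aryl ethers.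

Step 14
Reactants: 25 (2E,6E,10E,12R)-1-(2,5-dimethoxy-3-methylphenyl)-11-(hydroxymethyl)-3,7,15-trimethylhexadeca-2,6,10,14-tetraen-12-ol
Product: 26 2-[(2E,6E,10E,12R)-12-hydroxy-11-(hydroxymethyl)-3,7,15-trimethylhexadeca-2,6,10,14-tetraen-1-yl]-6-methylcyclohexa-2,5-diene-1,4-dione
Conditions: (NH4)2Ce(NO3)6 (2.5 equiv), MeCN/H2O (2:1), 0 °C, 15 min
Reagents that add atoms: water, O
Why: Oxidative demethylation of the para-dimethoxyarene by tetravalent cerium (two one-electron oxidations with attack of water and loss of methanol) gives the para-quinone, and the short cold contact spares the olefins and the allylic 1,3-diol.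

Compound list
1 | 4-methoxy-2-methylphenol | Cc1cc(OC)ccc1O | starting material
2 | 2-bromo-4-methoxy-6-methylphenol | Cc1cc(OC)cc(Br)c1O | intermediate
3 | 1-bromo-2,5-dimethoxy-3-methylbenzene | COc1cc(C)c(OC)c(Br)c1 | intermediate
4 | geranyl bromide, (2E)-1-bromo-3,7-dimethylocta-2,6-diene | CC(C)=CCC/C(C)=C/CBr | starting material
5 | (2,5-dimethoxy-3-methylphenyl)magnesium bromide | COc1cc(C)c(OC)c([Mg]Br)c1 | intermediate
6 | 1-[(2E)-3,7-dimethylocta-2,6-dien-1-yl]-2,5-dimethoxy-3-methylbenzene | CC(C)=CCC/C(C)=C/Cc1cc(OC)cc(C)c1OC | intermediate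
7 | (2E,6E)-8-(2,5-dimethoxy-3-methylphenyl)-2,6-dimethylocta-2,6-dien-1-ol | OC/C(C)=C/CC/C(C)=C/Cc1cc(OC)cc(C)c1OC | intermediate
8 | (2E,6E)-8-bromo-1-(2,5-dimethoxy-3-methylphenyl)-3,7-dimethylocta-2,6-diene | BrC/C(C)=C/CC/C(C)=C/Cc1cc(OC)cc(C)c1OC | intermediate
9 | 2,2-dimethyl-1,3-dioxan-5-one | CC1(C)OCC(=O)CO1 | starting material
10 | RAMP, (R)-1-amino-2-(methoxymethyl)pyrrolidine | COC[C@H]1CCCN1N | starting material
11 | (R)-N-(2,2-dimethyl-1,3-dioxan-5-ylidene)-2-(methoxymethyl)pyrrolidin-1-amine | COC[C@H]1CCCN1N=C1COC(C)(C)OC1 | intermediate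
12 | prenyl bromide, 1-bromo-3-methylbut-2-ene | CC(C)=CCBr | starting material
13 | lithium azaenolate of 11 | COC[C@H]1CCCN1[N-]C1=COC(C)(C)OC1.[Li+] | intermediate
14 | (R)-N-[(4R)-2,2-dimethyl-4-(3-methylbut-2-en-1-yl)-1,3-dioxan-5-ylidene]-2-(methoxymethyl)pyrrolidin-1-amine (C=N geometry undefined) | CC(C)=CC[C@H]1OC(C)(C)OCC1=NN1CCC[C@@H]1COC | intermediate
15 | (4R)-2,2-dimethyl-4-(3-methylbut-2-en-1-yl)-1,3-dioxan-5-one | CC(C)=CC[C@H]1OC(C)(C)OCC1=O | intermediate
16 | ethyl (triphenylphosphoranylidene)acetate | CCOC(=O)C=P(c1ccccc1)(c1ccccc1)c1ccccc1 | starting material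
17 | ethyl (2E)-2-[(4R)-2,2-dimethyl-4-(3-methylbut-2-en-1-yl)-1,3-dioxan-5-ylidene]acetate | CC(C)=CC[C@H]1OC(C)(C)OC/C1=C\C(=O)OCC | intermediate
18 | (2E)-2-[(4R)-2,2-dimethyl-4-(3-methylbut-2-en-1-yl)-1,3-dioxan-5-ylidene]ethan-1-ol | CC(C)=CC[C@H]1OC(C)(C)OC/C1=C\CO | intermediate
19 | (2E)-2-[(4R)-2,2-dimethyl-4-(3-methylbut-2-en-1-yl)-1,3-dioxan-5-ylidene]ethyl methanesulfonate | CC(C)=CC[C@H]1OC(C)(C)OC/C1=C\COS(C)(=O)=O | intermediate
20 | (4R,5E)-5-(2-bromoethylidene)-2,2-dimethyl-4-(3-methylbut-2-en-1-yl)-1,3-dioxane | CC(C)=CC[C@H]1OC(C)(C)OC/C1=C\CBr | intermediate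
21 | (4R,5E)-2,2-dimethyl-4-(3-methylbut-2-en-1-yl)-5-[2-(phenylsulfonyl)ethylidene]-1,3-dioxane | CC(C)=CC[C@H]1OC(C)(C)OC/C1=C\CS(=O)(=O)c1ccccc1 | intermediate
22 | C9'-lithio derivative of 21 | CC(C)=CC[C@H]1OC(C)(C)OC/C1=C\[CH-]S(=O)(=O)c1ccccc1.[Li+] | intermediate
23 | (4R,5E)-5-[(4E,8E)-10-(2,5-dimethoxy-3-methylphenyl)-4,8-dimethyl-2-(phenylsulfonyl)deca-4,8-dien-1-ylidene]-2,2-dimethyl-4-(3-methylbut-2-en-1-yl)-1,3-dioxane (both C9' epimers) | CC(C)=CC[C@H]1OC(C)(C)OC/C1=C\C(C/C(C)=C/CC/C(C)=C/Cc1cc(OC)cc(C)c1OC)S(=O)(=O)c1ccccc1 | intermediate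
24 | (4R,5E)-5-[(4E,8E)-10-(2,5-dimethoxy-3-methylphenyl)-4,8-dimethyldeca-4,8-dien-1-ylidene]-2,2-dimethyl-4-(3-methylbut-2-en-1-yl)-1,3-dioxane | CC(C)=CC[C@H]1OC(C)(C)OC/C1=C\CC/C(C)=C/CC/C(C)=C/Cc1cc(OC)cc(C)c1OC | intermediate
25 | (2E,6E,10E,12R)-1-(2,5-dimethoxy-3-methylphenyl)-11-(hydroxymethyl)-3,7,15-trimethylhexadeca-2,6,10,14-tetraen-12-ol | CC(C)=CC[C@@H](O)/C(=C/CC/C(C)=C/CC/C(C)=C/Cc1cc(OC)cc(C)c1OC)CO | intermediate
26 | 2-[(2E,6E,10E,12R)-12-hydroxy-11-(hydroxymethyl)-3,7,15-trimethylhexadeca-2,6,10,14-tetraen-1-yl]-6-methylcyclohexa-2,5-diene-1,4-dione | CC(C)=CC[C@@H](O)/C(=C/CC/C(C)=C/CC/C(C)=C/CC1=CC(=O)C=C(C)C1=O)CO | target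

Total step count: 14. Longest linear sequence: 9 steps (steps 1–5 then 11–14, or steps 6–14).

Steps most likely to fail

Step 11. The lithiated sulfone may lose an acetal oxygen by vinylogous β-elimination before it is alkylated, or be alkylated sluggishly. The fallback sets out from 21 and removes the leaving-group character of the oxygens. The acetonide is hydrolysed first (AcOH/H2O/THF) to the diol sulfone (3R)-6-methyl-2-[(E)-2-(phenylsulfonyl)ethylidene]hept-5-ene-1,3-diol F1. Three equivalents of n-BuLi in THF/DMPU at −78 °C then give the bis-alkoxide carbanion, whose oxide substituents cannot depart, and C-alkylation with 8 should give (2E,6E,10E,12R)-1-(2,5-dimethoxy-3-methylphenyl)-11-(hydroxymethyl)-3,7,15-trimethyl-9-(phenylsulfonyl)hexadeca-2,6,10,14-tetraen-12-ol F2 as both C9 epimers. PdCl2(dppp)/LiBHEt3, with extra hydride for the two hydroxyls, then returns to the route at 25, making step 13 unnecessary.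

Step 12. Hydride may be delivered to C11' with transposition of the olefin, or the allylpalladium intermediate may interconvert syn and anti forms and erode the 10'E geometry. The fallback sets out from 23 and replaces the metal-allyl hydride substitution by electron-transfer cleavage of the C–S bond: Na(Hg), Na2HPO4, MeOH/THF, −20 °C. The allyl anion is protonated by methanol at the less hindered C9', and the route is rejoined at 24. It makes no new compound (F0).

Step 4. The allylic oxidation may stall, over-oxidise, or attack the allylic positions of the inner C2'=C3' olefin. The fallback sets out from 6 and installs the C8' oxygen by olefin cross-metathesis instead of C–H oxidation. Methacrolein with (H2IMes)(PCy3)Cl2Ru=CHPh (second-generation Grubbs catalyst) in CH2Cl2 at 40 °C exchanges the terminal isopropylidene, the only unhindered olefin, for the E enal (2E,6E)-8-(2,5-dimethoxy-3-methylphenyl)-2,6-dimethylocta-2,6-dienal F3. Luche reduction (NaBH4, CeCl3·7H2O, MeOH, 0 °C) then returns to the route at 7.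

Further compounds
F1 | step 11 | (3R)-6-methyl-2-[(E)-2-(phenylsulfonyl)ethylidene]hept-5-ene-1,3-diol | CC(C)=CC[C@@H](O)/C(CO)=C/CS(=O)(=O)c1ccccc1
F2 | step 11 | (2E,6E,10E,12R)-1-(2,5-dimethoxy-3-methylphenyl)-11-(hydroxymethyl)-3,7,15-trimethyl-9-(phenylsulfonyl)hexadeca-2,6,10,14-tetraen-12-ol (both C9 epimers) | CC(C)=CC[C@@H](O)/C(CO)=C/C(C/C(C)=C/CC/C(C)=C/Cc1cc(OC)cc(C)c1OC)S(=O)(=O)c1ccccc1
F0 | step 12 | none | none
F3 | step 4 | (2E,6E)-8-(2,5-dimethoxy-3-methylphenyl)-2,6-dimethylocta-2,6-dienal | O=C/C(C)=C/CC/C(C)=C/Cc1cc(OC)cc(C)c1OC
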